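**Retrosynthetic overview**
- The strategy rests on the maleimide ring: its tetrasubstituted C3'=C4' alkene (C3' carries the chroman-7-ylmethyl CH2, C4' the 4-hydroxyphenyl ring) lies between two interchangeable imide carbonyls C2' and C5', so it maps onto the C≡C of a 1,3-diarylpropyne in either orientation.
- The NH imide 25 comes from anhydride 23, which comes from N-benzyl imide 21; 21 is cut into alkyne 19, benzyl isocyanate 20 and CO ([2+2+1], forming C3'–C2', C4'–C5' and one C(=O)–N).
- Alkyne 19 is cut at the C(sp3)–C(sp) bond into benzylic bromide 12 and the arylethynyl Grignard reagent 18.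
- The (S)-C3 centre of the chroman comes from Jacobsen epoxidation of 7-bromo-2,2-dimethylchromene 5 and hydride opening at C4; the C7 bromide is then turned into CH2Br.
- Ring order: both benzene rings are bought; the pyran ring is closed first (step 1); the five-membered imide ring is closed last (step 11) and re-formed as anhydride and NH imide in steps 12 and 13.

Key step: step 11

Remark on the chemistry: the target SMILES gives (S) at chroman C3 (priorities O > C2 > C4 > H), and silylation does not change this descriptor. Maleimide locants are N1', C2'(=O), C3', C4', C5'(=O). 2-Methylprop-1-enylmagnesium bromide is taken as the commercial THF solution.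

**Step 1**
Reactants: 1 4-bromo-2-hydroxybenzaldehyde; 2 2-methylprop-1-enylmagnesium bromide
Product: 5 7-bromo-2,2-dimethyl-2H-chromene, via allylic alcohol 3 (not isolated), via ortho-quinone methide 4 (not isolated)
Conditions: 2 (2.5 equiv), THF, 0 °C to rt; aq. NH4Cl; crude 3, PPTS (cat.), toluene, 80 °C
Reagents that add atoms: none
Why: Grignard addition to the aldehyde (the first equivalent is spent on the phenol) gives allylic benzylic alcohol 3, which loses water under mild acid to ortho-quinone methide 4, and oxa-6π electrocyclisation of 4 closes the pyran ring with the bromide fixed at C7 and no regioisomer possible.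

**Step 2**
Reactants: 5 7-bromo-2,2-dimethyl-2H-chromene
Product: 6 (3S,4S)-7-bromo-3,4-epoxy-2,2-dimethylchromane
Conditions: (S,S)-N,N'-bis(3,5-di-tert-butylsalicylidene)cyclohexane-1,2-diaminomanganese chloride [(S,S)-(salen)MnCl, 4 mol %], 4-phenylpyridine N-oxide (0.2 equiv), aq. NaOCl (pH 11.3 buffer), CH2Cl2, 0 °C
Reagents that add atoms: sodium hypochlorite, [Na+].[O-]Cl
Why: Jacobsen–Katsuki epoxidation, for which cis-disubstituted aryl-conjugated 2,2-dimethylchromenes are among the best substrates; the (S,S)-salen ligand should direct oxo transfer to the alkene face that gives the (3S,4S)-oxirane and thereby sets C3.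

**Step 3**
Reactants: 6 (3S,4S)-7-bromo-3,4-epoxy-2,2-dimethylchromane
Product: 7 (S)-7-bromo-2,2-dimethylchroman-3-ol
Conditions: LiAlH4, THF, 0 °C, short reaction time; Fieser work-up
Reagents that add atoms: none
Why: SN2 epoxide opening by hydride at the benzylic C4 (C3 is neopentyl-like next to the quaternary C2) leaves the C3–O bond and hence the (S) configuration untouched, and at 0 °C the aryl bromide should not be reduced.

**Step 4**
Reactants: 7 (S)-7-bromo-2,2-dimethylchroman-3-ol
Product: 8 (S)-[(7-bromo-2,2-dimethylchroman-3-yl)oxy](tert-butyl)dimethylsilane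
Conditions: TBSOTf, 2,6-lutidine, CH2Cl2, 0 °C
Reagents that add atoms: tert-butyldimethylsilyl trifluoromethanesulfonate, CC(C)(C)[Si](C)(C)OS(=O)(=O)C(F)(F)F
Why: Silylation of the hindered secondary alcohol with the reactive silyl triflate removes the only acidic proton before the organolithium step and later keeps the hydroxyl from adding to the isocyanate.

**Step 5**
Reactants: 8 (S)-[(7-bromo-2,2-dimethylchroman-3-yl)oxy](tert-butyl)dimethylsilane
Product: 11 [(S)-3-(tert-butyldimethylsilyloxy)-2,2-dimethylchroman-7-yl]methanol, via aryllithium 9 (not isolated), via aldehyde 10 (not isolated)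
Conditions: n-BuLi (1.1 equiv), THF, −78 °C; DMF, −78 to 0 °C; then MeOH, NaBH4, 0 °C
Reagents that add atoms: N,N-dimethylformamide, CN(C)C=O
Why: Bromine–lithium exchange, Bouveault formylation of aryllithium 9 with DMF and borohydride reduction of aldehyde 10 in the same flask install the benzylic carbon at C7, and the silyl ether and the chroman ether are inert to all three reagents.

**Step 6**
Reactants: 11 [(S)-3-(tert-butyldimethylsilyloxy)-2,2-dimethylchroman-7-yl]methanol
Product: 12 (S)-7-(bromomethyl)-3-(tert-butyldimethylsilyloxy)-2,2-dimethylchromane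
Conditions: CBr4, PPh3, CH2Cl2, 0 °C
Reagents that add atoms: tetrabromomethane, BrC(Br)(Br)Br
Why: Appel bromination converts the primary benzylic alcohol into the bromide under neutral conditions that should leave the silyl ether intact.

**Step 7**
Reactants: 13 4-iodophenol
Product: 14 tert-butyl(4-iodophenoxy)dimethylsilane
Conditions: TBSCl, imidazole, DMF, rt
Reagents that add atoms: tert-butyldimethylsilyl chloride, CC(C)(C)[Si](C)(C)Cl
Why: Imidazole-mediated silylation masks the phenol so that it neither quenches the Grignard reagent of step 10 nor adds to the isocyanate in step 11.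

**Step 8**
Reactants: 14 tert-butyl(4-iodophenoxy)dimethylsilane; 15 ethynyltrimethylsilane
Product: 16 tert-butyldimethyl{4-[(trimethylsilyl)ethynyl]phenoxy}silane
Conditions: PdCl2(PPh3)2 (2 mol %), CuI (4 mol %), Et3N, THF, rt
Reagents that add atoms: none
Why: Sonogashira coupling of the aryl iodide proceeds at room temperature, and the silyl cap on the acetylene prevents double arylation.

**Step 9**
Reactants: 16 tert-butyldimethyl{4-[(trimethylsilyl)ethynyl]phenoxy}silane
Product: 17 tert-butyl(4-ethynylphenoxy)dimethylsilane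
Conditions: AgNO3 (10 mol %), acetone/H2O, rt
Reagents that add atoms: none
Why: Silver-catalysed protodesilylation cleaves only the C(sp)–SiMe3 bond through a silver acetylide, whereas carbonate in methanol would also strip the aryl silyl ether.

**Step 10**
Reactants: 17 tert-butyl(4-ethynylphenoxy)dimethylsilane; 12 (S)-7-(bromomethyl)-3-(tert-butyldimethylsilyloxy)-2,2-dimethylchromane
Product: 19 (S)-3-(tert-butyldimethylsilyloxy)-7-{3-[4-(tert-butyldimethylsilyloxy)phenyl]prop-2-yn-1-yl}-2,2-dimethylchromane, via alkynylmagnesium bromide 18 (not isolated)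
Conditions: 17 (1.3 equiv), EtMgBr, THF, 0 to 50 °C; CuBr (10 mol %), then 12, THF, reflux
Reagents that add atoms: none
Why: Deprotonation of the terminal alkyne by the ethyl Grignard reagent and copper-catalysed C(sp)–C(sp3) cross-coupling of alkynylmagnesium bromide 18 with the benzylic bromide should give the 1,3-diarylpropyne without a strong free base that would isomerise it to the allene.

**Step 11**
Reactants: 19 (S)-3-(tert-butyldimethylsilyloxy)-7-{3-[4-(tert-butyldimethylsilyloxy)phenyl]prop-2-yn-1-yl}-2,2-dimethylchromane; 20 benzyl isocyanate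
Product: 21 N-benzyl-3-{[(S)-3-(tert-butyldimethylsilyloxy)-2,2-dimethylchroman-7-yl]methyl}-4-[4-(tert-butyldimethylsilyloxy)phenyl]maleimide
Conditions: Ru3(CO)12 (5 mol %), CO (1–3 atm), 20 (1.5 equiv), mesitylene, 130 °C
Reagents that add atoms: carbon monoxide, [C-]#[O+]
Why: Ru3(CO)12 breaks up under CO into mononuclear zerovalent ruthenium carbonyls, on which the alkyne of 19 and the C=N bond of 20 couple oxidatively to a five-membered azaruthenacycle (Ru–C=C–C(=O)–N), CO inserts into the Ru–C(vinyl) bond, and C(acyl)–N reductive elimination releases 21 and returns zerovalent ruthenium. The closest known reaction type is the Ru3(CO)12-catalysed [2+2+1] cocyclisation of internal alkynes, isocyanates and CO to tetrasubstituted maleimides, and an alkyne carrying one aryl group and one benzylic CH2 group is an aryl/alkyl alkyne of that class. The only ring formed, the five-membered imide, closes on the metal by reductive elimination from the six-membered acyl(amido)ruthenacycle, which makes C3'–C2', C4'–C5' and one C(=O)–N bond in a single operation. No stereocentre is created, and the silylated C3 centre is remote and not epimerisable under these neutral conditions. Regioselectivity is not required, because each alkyne carbon ends up attached to one of two equivalent imide carbonyls, so either insertion sense gives 21. The step needs chemoselectivity against propargyl-to-allene isomerisation at the doubly activated CH2, alkyne cyclotrimerisation and isocyanate trimerisation, which the base-free medium, the CO atmosphere that keeps ruthenium saturated, the excess of 20 and the absence of free hydroxyl groups in 19 should secure.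

**Step 12**
Reactants: 21 N-benzyl-3-{[(S)-3-(tert-butyldimethylsilyloxy)-2,2-dimethylchroman-7-yl]methyl}-4-[4-(tert-butyldimethylsilyloxy)phenyl]maleimide
Product: 23 3-{[(S)-3-(tert-butyldimethylsilyloxy)-2,2-dimethylchroman-7-yl]methyl}-4-(4-hydroxyphenyl)furan-2,5-dione, via maleic diacid 22 (not isolated)
Conditions: KOH (excess), EtOH/H2O, reflux; then 2 M HCl to pH 1, rt
Reagents that add atoms: potassium hydroxide, [K+].[OH-]
Why: Saponification of the N-benzyl imide to the maleate (which also cleaves the aryl silyl ether) is followed on acidification by spontaneous cyclodehydration of the cis-diacid 22 of the tetrasubstituted alkene to the anhydride, and the hindered secondary silyl ether should withstand both media.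

**Step 13**
Reactants: 23 3-{[(S)-3-(tert-butyldimethylsilyloxy)-2,2-dimethylchroman-7-yl]methyl}-4-(4-hydroxyphenyl)furan-2,5-dione
Product: 24 3-{[(S)-3-(tert-butyldimethylsilyloxy)-2,2-dimethylchroman-7-yl]methyl}-4-(4-hydroxyphenyl)-1H-pyrrole-2,5-dione
Conditions: HMDS (10 equiv), MeOH (5 equiv), DMF, rt; dilute aq. HCl work-up
Reagents that add atoms: hexamethyldisilazane, C[Si](C)(C)N[Si](C)(C)C
Why: Anhydride-to-imide exchange with HMDS/methanol as a mild in situ ammonia source proceeds at room temperature, so the benzylic CH2 and the silyl ether see neither heat nor strong base, and any trimethylsilyl group taken up by the phenol is lost on the acidic work-up.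

**Step 14**
Reactants: 24 3-{[(S)-3-(tert-butyldimethylsilyloxy)-2,2-dimethylchroman-7-yl]methyl}-4-(4-hydroxyphenyl)-1H-pyrrole-2,5-dione
Product: 25 asperimide C
Conditions: HF·pyridine, THF/pyridine, 0 °C to rt
Reagents that add atoms: none
Why: Fluoride-mediated desilylation under buffered, non-basic conditions should free the C3 hydroxyl without touching the imide, the benzylic CH2 or the configuration at C3.

**Compound list**
1 | 4-bromo-2-hydroxybenzaldehyde | O=Cc1ccc(Br)cc1O | starting material
2 | 2-methylprop-1-enylmagnesium bromide | CC(C)=C[Mg]Br | starting material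
3 | 5-bromo-2-(1-hydroxy-3-methylbut-2-en-1-yl)phenol (racemic) | CC(C)=CC(O)c1ccc(Br)cc1O | intermediate
4 | 3-bromo-6-(3-methylbut-2-en-1-ylidene)cyclohexa-2,4-dien-1-one (ortho-quinone methide) | CC(C)=CC=C1C=CC(Br)=CC1=O | intermediate
5 | 7-bromo-2,2-dimethyl-2H-chromene | CC1(C)C=Cc2ccc(Br)cc2O1 | intermediate
6 | (3S,4S)-7-bromo-3,4-epoxy-2,2-dimethylchromane | CC1(C)Oc2cc(Br)ccc2[C@@H]2O[C@H]12 | intermediate
7 | (S)-7-bromo-2,2-dimethylchroman-3-ol | CC1(C)Oc2cc(Br)ccc2C[C@@H]1O | intermediate
8 | (S)-[(7-bromo-2,2-dimethylchroman-3-yl)oxy](tert-butyl)dimethylsilane | CC1(C)Oc2cc(Br)ccc2C[C@@H]1O[Si](C)(C)C(C)(C)C | intermediate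
9 | [(S)-3-(tert-butyldimethylsilyloxy)-2,2-dimethylchroman-7-yl]lithium | CC1(C)Oc2cc([Li])ccc2C[C@@H]1O[Si](C)(C)C(C)(C)C | intermediate
10 | (S)-3-(tert-butyldimethylsilyloxy)-2,2-dimethylchromane-7-carbaldehyde | CC1(C)Oc2cc(C=O)ccc2C[C@@H]1O[Si](C)(C)C(C)(C)C | intermediate
11 | [(S)-3-(tert-butyldimethylsilyloxy)-2,2-dimethylchroman-7-yl]methanol | CC1(C)Oc2cc(CO)ccc2C[C@@H]1O[Si](C)(C)C(C)(C)C | intermediate
12 | (S)-7-(bromomethyl)-3-(tert-butyldimethylsilyloxy)-2,2-dimethylchromane | CC1(C)Oc2cc(CBr)ccc2C[C@@H]1O[Si](C)(C)C(C)(C)C | intermediate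
13 | 4-iodophenol | Oc1ccc(I)cc1 | starting material
14 | tert-butyl(4-iodophenoxy)dimethylsilane | CC(C)(C)[Si](C)(C)Oc1ccc(I)cc1 | intermediate
15 | ethynyltrimethylsilane | C#C[Si](C)(C)C | starting material
16 | tert-butyldimethyl{4-[(trimethylsilyl)ethynyl]phenoxy}silane | CC(C)(C)[Si](C)(C)Oc1ccc(C#C[Si](C)(C)C)cc1 | intermediate
17 | tert-butyl(4-ethynylphenoxy)dimethylsilane | CC(C)(C)[Si](C)(C)Oc1ccc(C#C)cc1 | intermediate
18 | {[4-(tert-butyldimethylsilyloxy)phenyl]ethynyl}magnesium bromide | CC(C)(C)[Si](C)(C)Oc1ccc(C#C[Mg]Br)cc1 | intermediate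
19 | (S)-3-(tert-butyldimethylsilyloxy)-7-{3-[4-(tert-butyldimethylsilyloxy)phenyl]prop-2-yn-1-yl}-2,2-dimethylchromane | CC1(C)Oc2cc(CC#Cc3ccc(O[Si](C)(C)C(C)(C)C)cc3)ccc2C[C@@H]1O[Si](C)(C)C(C)(C)C | intermediate
20 | benzyl isocyanate | O=C=NCc1ccccc1 | starting material
21 | N-benzyl-3-{[(S)-3-(tert-butyldimethylsilyloxy)-2,2-dimethylchroman-7-yl]methyl}-4-[4-(tert-butyldimethylsilyloxy)phenyl]maleimide | CC1(C)Oc2cc(CC3=C(c4ccc(O[Si](C)(C)C(C)(C)C)cc4)C(=O)N(Cc5ccccc5)C3=O)ccc2C[C@@H]1O[Si](C)(C)C(C)(C)C | intermediate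
22 | (Z)-2-{[(S)-3-(tert-butyldimethylsilyloxy)-2,2-dimethylchroman-7-yl]methyl}-3-(4-hydroxyphenyl)but-2-enedioic acid (potassium salt in the basic flask, free acid on acidification) | CC1(C)Oc2cc(C/C(C(=O)O)=C(/C(=O)O)c3ccc(O)cc3)ccc2C[C@@H]1O[Si](C)(C)C(C)(C)C | intermediate
23 | 3-{[(S)-3-(tert-butyldimethylsilyloxy)-2,2-dimethylchroman-7-yl]methyl}-4-(4-hydroxyphenyl)furan-2,5-dione | CC1(C)Oc2cc(CC3=C(c4ccc(O)cc4)C(=O)OC3=O)ccc2C[C@@H]1O[Si](C)(C)C(C)(C)C | intermediate
24 | 3-{[(S)-3-(tert-butyldimethylsilyloxy)-2,2-dimethylchroman-7-yl]methyl}-4-(4-hydroxyphenyl)-1H-pyrrole-2,5-dione | CC1(C)Oc2cc(CC3=C(c4ccc(O)cc4)C(=O)NC3=O)ccc2C[C@@H]1O[Si](C)(C)C(C)(C)C | intermediate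
25 | asperimide C, 3-{[(S)-3-hydroxy-2,2-dimethylchroman-7-yl]methyl}-4-(4-hydroxyphenyl)-1H-pyrrole-2,5-dione | CC1(C)Oc2cc(CC3=C(c4ccc(O)cc4)C(=O)NC3=O)ccc2C[C@@H]1O | target

**Step count**
Total: 14 steps. Longest linear sequence: 11 steps (steps 1–6 and 10–14); steps 7–9 build the alkyne arm.

**Steps most likely to fail**

Step 11. The ruthenium catalyst may move the propargylic hydrogen and isomerise the alkyne to the aryl-conjugated allene, or trimerise the alkyne faster than it takes up isocyanate and CO. The fallback builds the imide by cross-coupling on a preformed maleimide; it sets out from bromide 12 and returns at 21. Zinc dust and LiCl in THF should insert into the C–Br bond of 12 to give {[(S)-3-(tert-butyldimethylsilyloxy)-2,2-dimethylchroman-7-yl]methyl}zinc bromide F1. Commercial N-benzyl-2,3-dibromomaleimide (O=C1C(Br)=C(Br)C(=O)N1Cc1ccccc1) is mono-arylated by Suzuki–Miyaura coupling with one equivalent of commercial 4-(tert-butyldimethylsilyloxy)phenylboronic acid (Pd(PPh3)4, K3PO4, dioxane, 60 °C) to give N-benzyl-3-bromo-4-[4-(tert-butyldimethylsilyloxy)phenyl]maleimide F2. Negishi coupling of F1 with F2 (Pd(OAc)2, SPhos, THF, rt) forms the C3'–CH2 bond and gives 21.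

Step 10. Under the basic organomagnesium/copper conditions the product may undergo a 1,3-prototropic shift to the diaryl allene, and either partner may homocouple. The fallback forms the C(sp)–C(sp2) bond last; it sets out from 12 and returns at 19. Alkyne 15 is deprotonated with EtMgBr to [(trimethylsilyl)ethynyl]magnesium bromide F3, which is coupled with 12 under CuBr catalysis to (S)-tert-butyl{2,2-dimethyl-7-[3-(trimethylsilyl)prop-2-yn-1-yl]chroman-3-yloxy}dimethylsilane F4. The CH2 of F4 is activated by one aryl group only and is much less prone to isomerise. AgNO3-catalysed protodesilylation gives (S)-tert-butyl[2,2-dimethyl-7-(prop-2-yn-1-yl)chroman-3-yloxy]dimethylsilane F5. Sonogashira coupling of F5 with iodide 14 (PdCl2(PPh3)2, CuI, Et3N, THF, rt) then gives 19.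

Step 12. Hot hydroxide may shift the ring double bond toward the benzylic CH2 (arylidene succinate formation), stall at the ring-opened amic acid, or erode the secondary silyl ether. The fallback avoids hydroxide with an acid-cleavable nitrogen substituent; it sets out from 19 and returns at 25. The cocyclisation of step 11 is run with 2,4-dimethoxybenzyl isocyanate (COc1ccc(CN=C=O)c(OC)c1) in place of 20, giving N-(2,4-dimethoxybenzyl)-3-{[(S)-3-(tert-butyldimethylsilyloxy)-2,2-dimethylchroman-7-yl]methyl}-4-[4-(tert-butyldimethylsilyloxy)phenyl]maleimide F6. Acidolysis with TFA/anisole at 60 °C should remove the dimethoxybenzyl group and, with it, the secondary silyl ether, giving after methanolic work-up 3-{[(S)-3-hydroxy-2,2-dimethylchroman-7-yl]methyl}-4-[4-(tert-butyldimethylsilyloxy)phenyl]-1H-pyrrole-2,5-dione F7. HF·pyridine in THF then removes the remaining silyl group and gives 25, so no hydroxide, anhydride or HMDS stage is needed.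

**Further compounds**
F1 | step 11 | {[(S)-3-(tert-butyldimethylsilyloxy)-2,2-dimethylchroman-7-yl]methyl}zinc bromide | CC1(C)Oc2cc(C[Zn]Br)ccc2C[C@@H]1O[Si](C)(C)C(C)(C)C
F2 | step 11 | N-benzyl-3-bromo-4-[4-(tert-butyldimethylsilyloxy)phenyl]maleimide | O=C1C(Br)=C(c2ccc(O[Si](C)(C)C(C)(C)C)cc2)C(=O)N1Cc1ccccc1
F3 | step 10 | [(trimethylsilyl)ethynyl]magnesium bromide | C[Si](C)(C)C#C[Mg]Br
F4 | step 10 | (S)-tert-butyl{2,2-dimethyl-7-[3-(trimethylsilyl)prop-2-yn-1-yl]chroman-3-yloxy}dimethylsilane | CC1(C)Oc2cc(CC#C[Si](C)(C)C)ccc2C[C@@H]1O[Si](C)(C)C(C)(C)C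
F5 | step 10 | (S)-tert-butyl[2,2-dimethyl-7-(prop-2-yn-1-yl)chroman-3-yloxy]dimethylsilane | CC1(C)Oc2cc(CC#C)ccc2C[C@@H]1O[Si](C)(C)C(C)(C)C
F6 | step 12 | N-(2,4-dimethoxybenzyl)-3-{[(S)-3-(tert-butyldimethylsilyloxy)-2,2-dimethylchroman-7-yl]methyl}-4-[4-(tert-butyldimethylsilyloxy)phenyl]maleimide | CC1(C)Oc2cc(CC3=C(c4ccc(O[Si](C)(C)C(C)(C)C)cc4)C(=O)N(Cc5ccc(OC)cc5OC)C3=O)ccc2C[C@@H]1O[Si](C)(C)C(C)(C)C
F7 | step 12 | 3-{[(S)-3-hydroxy-2,2-dimethylchroman-7-yl]methyl}-4-[4-(tert-butyldimethylsilyloxy)phenyl]-1H-pyrrole-2,5-dione | CC1(C)Oc2cc(CC3=C(c4ccc(O[Si](C)(C)C(C)(C)C)cc4)C(=O)NC3=O)ccc2C[C@@H]1O
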